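The grey and violet runs differ in substrate charge, and they stop at different heights. Between their last two readings, grey's product rises 1.4 percentage points and violet's falls 1.2 points, changes of opposite sign against a scatter of 0.5 points. So I take the 2.0 min asked for as plateau.

common to all: free catalyst 1 mol%

| run | substrate | partner | remark | time |
|---|---|---|---|---|
| grey | 4.6 mM | 1.2 equiv | run made earlier |  |
| violet | 7.8 mM | 1.2 equiv | run made earlier |  |
| midnight | 10 mM | 1.20 equiv |  | 2.0 min |
| winter | 6.0 mM | 1.20 equiv |  | 2.0 min |

| run | time / s | product / % | substrate / % |
|---|---|---|---|
| grey | 10.0 | 19.7 | 81.1 |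
| grey | 20.0 | 31.6 | 67.0 |
| grey | 30.0 | 38.9 | 60.0 |
| grey | 40.0 | 42.5 | 55.3 |
| grey | 50.0 | 43.9 | 53.8 |
| grey | 60.0 | 45.3 | 53.9 |
| violet | 10.0 | 28.1 | 70.0 |
| violet | 20.0 | 45.9 | 52.7 |
| violet | 30.0 | 54.0 | 44.4 |
| violet | 40.0 | 57.6 | 40.9 |
| violet | 50.0 | 58.5 | 40.6 |
| violet | 60.0 | 57.3 | 41.2 |

(readings scatter by 0.5 percentage points)

- the numbers in the tables scatter with a standard deviation of 0.5 percentage points
- where the amount of substrate changes, what is given in equivalents or mol% on it follows

- which of the two ends with the higher amount of product, in percent of the substrate charged ("neither" if they lie within 2 percentage points) (midnight / winter / neither)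
- product at the end, in percent of the substrate charged, midnight
- product at the end, in percent of the substrate charged, winter

I work with Q, the product reading over the substrate reading at the plateau. The last readings give Q = 0.840 for grey and 1.39 for violet. In powers of ten, the charge rises by 0.229 and Q by 0.219, so the slope is 0.954. Carried from violet to midnight, that gives Q = 1.76. Product and substrate together average 98.6% over the last two rows, so product is that balance times Q/(1+Q), here 62.9%.

The weak link is one reading per run. I pool the last two rows instead, which gives Q = 0.828 and 1.42, and the slope becomes 1.02. I call this the plateau order: the rise of log Q per rise of log charge, at 1.2 equiv and 1 mol%. It gives Q = 1.82 for midnight and 1.08 for winter. I commit to 63.7% for midnight and 51.3% for winter, a gap wider than the margin.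

The forecast says midnight, with 63.5% (60% to 67%) and 51.5% (49% to 54%): “All of these agree, so midnight ends higher”.

The flask gives midnight, with 63.8% for midnight and 51.8% for winter.

    substrate + free catalyst → catalyst intermediate A (k = 760 L mol⁻¹ s⁻¹)
    partner + catalyst intermediate A → catalyst intermediate B (k = 1600 L mol⁻¹ s⁻¹)
    catalyst intermediate B ⇌ by-product + catalyst intermediate C (K = 0.00580 M, k = 22.0 s⁻¹)
    catalyst intermediate C → free catalyst + product (k = 1100 s⁻¹)
    partner → decomposed reagent (k = 0.0480 s⁻¹)

Winter's Q of 1.10, carried by the plateau order, gives 1.84 for midnight, whose own Q is 1.81. Carried on to the same flask with 17 mM of substrate, midnight's Q gives 3.11, or 74.6% product, and that flask gives 75.1%. In midnight, half of the turnover of partner with catalyst intermediate A is done by 0.152 min, while partner also decays to decomposed reagent with a half-life of 0.24 min on that path alone. By 2.00 min in midnight partner, the limiting reagent, stands at 0%, with 5.62 mM of decomposed reagent beside 6.38 mM of by-product, and catalyst intermediate A, the resting state, holds 100% of the catalyst.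

Readings and results are simulated on assumed constants, and the scatter is random.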